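The chemist taking over this bench finds the flasks ash, alder, birch and larch charged alike, at different temperatures, beside the earlier runs red, teal and green.

| setting | red | teal | green | ash | alder | birch | larch |
|---|---|---|---|---|---|---|---|
| substrate | 0.60 M | 0.60 M | 0.60 M | 0.60 M | 0.60 M | 0.60 M | 0.60 M |
| gas | 200 mM (held) | 200 mM (held) | 200 mM (held) | 200 mM (held) | 200 mM (held) | 200 mM (held) | 200 mM (held) |
| free catalyst | 90 mM | 90 mM | 45 mM | 90 mM | 90 mM | 90 mM | 90 mM |
| impurity | 46 mM | 73 mM | 33 mM | 33 mM | 33 mM | 33 mM | 33 mM |
| temperature | −5 °C | 25 °C | −5 °C | 0 °C | 50 °C | 25 °C |  |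
| remark | run made earlier | run made earlier | run made earlier |  |  |  | at 0 °C until 20 min, from then on at 50 °C |
| time |  |  |  | 30 min | 30 min | 30 min | 30 min |

| run | time / min | target / % | substrate / % |
|---|---|---|---|
| red | 2.50 | 0.2 | 99.9 |
| red | 4.00 | 0.1 | 99.5 |
| red | 6.00 | 1.3 | 99.1 |
| red | 8.00 | 1.7 | 98.2 |
| red | 12.0 | 3.7 | 95.7 |
| red | 20.0 | 8.2 | 91.7 |
| red | 30.0 | 12.9 | 85.9 |
| teal | 0.417 | 0.3 | 99.5 |
| teal | 1.33 | 0.8 | 99.3 |
| teal | 2.50 | 2.3 | 96.7 |
| teal | 4.00 | 5.1 | 94.7 |
| teal | 6.00 | 6.9 | 91.9 |
| teal | 8.00 | 9.1 | 88.9 |
| green | 6.00 | 1.7 | 99.5 |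
| green | 12.0 | 4.1 | 95.7 |
| green | 20.0 | 7.4 | 92.3 |
| green | 25.0 | 10.9 | 89.0 |
| green | 30.0 | 14.2 | 87.1 |

(readings scatter by 0.5 percentage points)

- the best flask by amount of target, in percent of the substrate charged; "all alike" if 1.5 percentage points covers them all (ash / alder / birch / larch / all alike)
- amount of target at the end, in percent of the substrate charged, ash
- amount of target at the end, in percent of the substrate charged, alder
- amount of target at the end, in percent of the substrate charged, birch
- amount of target at the end, in percent of the substrate charged, larch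

- at the start none of reagent is dissolved
- what was read earlier has a scatter of 0.5 percentage points, one standard deviation
- reactions considered so far: substrate + reagent <-> target; substrate + reagent <-> isomer of the product; target + free catalyst <-> isomer of the product + free catalyst; gas <-> reagent; reagent <-> dormant form; free catalyst + impurity -> spent catalyst

Impurity takes free catalyst one to one into spent catalyst, and it is the smaller charge, the limiting reagent of that side step. So once it is consumed, each flask holds W = 57.0 mM, the working catalyst, defined as free catalyst charged minus impurity charged. That is 63.3% of the catalyst charge, with the rest as spent catalyst.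

W does not show in the target of the cold runs. Red, with W = 44.0 mM, read 12.9% at 30.0 min, and green, with W = 12.0 mM, read 14.2% at 30.0 min. Red thus held more W. Its last target reading nevertheless stands lower than that of green. The target therefore reads as made without catalyst, and W belongs to its onward step to isomer. Teal, with W = 17.0 mM, already lacked 2 percentage points of its balance at 8.00 min.

This reckoning gives W and no target figure. The forecast gives these: ash best, with 13.5% in ash, 6% in alder, 8% in birch and 4.5% in larch. Its ground: “With 57 mM free catalyst, warm flasks should drain target toward isomer, so cold wins.”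

Birch holds most, 21.2%, against 17.7% in ash, 18.2% in alder and 15.7% in larch. At 30.0 min, birch still makes target 1.40 times faster than it uses it up. Free catalyst stands at 63.3% of its charge in birch and 63.3% in ash, the share W gave, and at that equal W isomer stands at 17.9% in birch and 1.79% in ash.

    substrate + reagent ⇌ target (K = 10.7 /M, k = 1.36 /M/min, Ea = 70.0 kJ/mol, ΔH = 14.0 kJ/mol)
    substrate + reagent ⇌ isomer of the product (K = 130 /M, k = 0.0887 /M/min, Ea = 78.0 kJ/mol, ΔH = −41.0 kJ/mol)
    target + free catalyst ⇌ isomer of the product + free catalyst, rate k3*[free catalyst]*[target] forward; the back reaction follows from the equilibrium constant (k = 0.586 /M/min, Ea = 66.0 kJ/mol)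
    gas ⇌ reagent, rate k4*(csat - [reagent]) (kL = 0.0724 /min)
    reagent ⇌ dormant form (K = 3.10, k = 0.270 /min, Ea = 83.0 kJ/mol, ΔH = −1.00 kJ/mol)
    free catalyst + impurity → spent catalyst (k = 72.4 /M/min, Ea = 46.0 kJ/mol)
    (constants at 25 °C)

A neighbour of birch is charged with 0.22 M of free catalyst, so its W is 187 mM, which is 85.0% of its charge and 3.28 times the W of birch. The simulated neighbour ends with free catalyst at 85.0%, isomer at 30.6% and target at 12.9%, less than in birch.

The earlier runs and the new flask are simulated for substances that don't exist; the scatter is artificial.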